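The question is how the charge of starting material, the limiting reagent, is divided at the end of the run, and how far dissolved target then stands from saturation.

| setting | grey | flask |
|---|---|---|
| starting material | 0.80 M | 0.80 M |
| remark | the very flask that is asked about, followed so far |  |
| time |  | 80 min |

grey run (percent of the starting material charged)

| time / min | target / % | crystals / % | starting material / % |
|---|---|---|---|
| 3.00 | 47.5 | 17.9 | 51.4 |
| 8.00 | 72.0 | 49.3 | 24.3 |
| 15.0 | 83.7 | 74.4 | 10.9 |
| 25.0 | 90.9 | 85.5 | 5.3 |

(each reading ± 1 percentage point)

- amounts and yields of target count crystals too
- given per volume of solution although it is solid: crystals
- the numbers in the tables scatter with a standard deviation of 1 percentage point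

- amount of target and crystals together at 80 min, in percent of the starting material charged
- concentration of target in solution at 80 min, in percent of saturation

The books open with the crystals. Dissolved target is target minus crystals, and crystal growth between readings follows it, as a share of the charge:

growth 0.0628 /min at mean dissolved target 26.2%

growth 0.0111 /min at mean dissolved target 7.35%

slope 0.275 /min, so growth reaches zero at 3.31% of the charge

That crossing, where crystals stop drawing target from solution, is read as the saturation concentration c_sat = 0.0265 M. The remaining entries are my own reckoning:

starting material, if it keeps its last ratio to dissolved target: 3.25%

missing from target plus starting material at the last reading: 3.80%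

target and crystals, the remainder: 92.9%

In the grey run, with starting material still feeding target, the excess of dissolved target over c_sat fell between 8.00 min and 25.0 min with a half-life read as 5.29 min, far shorter than the 80 min allowed, so c_target should stand near 100% of saturation.

The forecast gives 94% and 102%, reasoning that “the solution sits essentially at saturation”.

The flask gives 92.5% and 101%, after standing at 807% of saturation at 8.00 min. With c_sat, 3.31% of the charge stays dissolved, which puts crystals at 89.2%, beside 90.0% in the flask at 80.0 min.

    starting material ⇌ target (K = 1.40, k = 0.290 /min)
    target ⇌ isomer of the product (K = 2.10, k = 0.0180 /min)
    crystals ⇌ target, rate k3*(cs3 - [target]) while solid is left; crystals form when [target] > cs3 (solubility = 20.0 mM, k = 0.290 /min)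

In the second flask, charged with 0.32 M, the same c_sat is 8.28% of the charge, a larger share than in the first. Computed, that flask holds 86.4% target and crystals together and 80.3% crystals, a gap of 6.1 points.

The data are calculated with constants of no real substance, noise included.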